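The carbocycle (ring B) of the 2,3-dihydrobenzofuran-4,6-dione core is a 1,3,5-trioxygenated ring: its quaternary C5 (gem-dimethyl) lies between the C4 and C6 ketones as a non-enolisable dimethylmalonyl unit, and the oxygen on C7a is already the ring A ether oxygen, so it cannot be acylated. Ring B is therefore cut at C3a–C4 and C6–C7. A [3+3] double C-acylation of the silyl dienol ether of an enantiopure 2-(acylmethylene)oxolane with dimethylmalonyl dichloride forms both bonds and ring B at once and delivers the β-triketone directly. The oxolane arises from a diketone dianion and the bromide of Sharpless-derived (2R,3R)-epoxygeraniol.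

Key step: step 4

Remark: the target is a β-triketone whose enol tautomers interconvert, so the drawn exocyclic enol (OH hydrogen-bonded to the C6 carbonyl) is treated as the resting tautomer and not as a separate stereochemical element; the core is numbered as a benzofuran (O1, C2, C3, C3a, C4 to C7, C7a), and the E/Z geometry of compound 6 is irrelevant because that double bond is moved in step 4.

Step 1
Reactants: 1 geraniol, (2E)-3,7-dimethylocta-2,6-dien-1-ol
Product: 2 [(2R,3R)-3-methyl-3-(4-methylpent-3-en-1-yl)oxiran-2-yl]methanol, (2R,3R)-2,3-epoxygeraniol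
Conditions: Ti(OiPr)4 (5 mol%), D-(−)-diethyl tartrate (7.5 mol%), t-BuOOH (anhydrous, 2 equiv), 4 Å MS, CH2Cl2, −20 °C
Reagents that add atoms: tert-butyl hydroperoxide, CC(C)(C)OO
Why: Katsuki–Sharpless asymmetric epoxidation, in which the titanium tartrate catalyst binds the allylic hydroxyl so that only the 2,3-alkene is epoxidised (the 6,7-alkene is untouched) and the D-(−)-tartrate ligand directs oxygen to the face of the E-alkene that gives the (2R,3R) epoxide, which sets both stereocentres of the route (the quaternary carbon becomes the (R)-carbinol, the oxirane CH is inverted later to the (S) ring carbon).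

Step 2
Reactants: 2 (2R,3R)-2,3-epoxygeraniol
Product: 3 (2R,3S)-3-(bromomethyl)-2-methyl-2-(4-methylpent-3-en-1-yl)oxirane
Conditions: CBr4, PPh3, CH2Cl2, 0 °C
Reagents that add atoms: carbon tetrabromide, BrC(Br)(Br)Br
Why: Appel reaction, in which the primary hydroxyl is activated as an alkoxyphosphonium ion and displaced by bromide at the CH2 under neutral conditions that leave the epoxide and both stereocentres unchanged (the descriptor of the oxirane CH changes from R to S only because CH2Br gains CIP priority).

Step 3
Reactants: 3 (2R,3S)-3-(bromomethyl)-2-methyl-2-(4-methylpent-3-en-1-yl)oxirane; 4 5-methylhexane-2,4-dione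
Product: 6 (1E)-1-[(5S)-5-[(2R)-2-hydroxy-6-methylhept-5-en-2-yl]oxolan-2-ylidene]-3-methylbutan-2-one, via epoxy diketone enolate 5 (not isolated)
Conditions: 4 (1.3 equiv), LiN(iPr)2 (2.5 equiv), THF, 0 °C; then 3 (1.0 equiv), LiClO4 (2 equiv), −78 → 20 °C; aq. NH4Cl
Reagents that add atoms: none
Why: Domino alkylation/cyclisation of a 1,3-dicarbonyl dianion with an epibromohydrin-type electrophile, in which the terminal (methyl-derived) carbanion of the dianion displaces bromide to give enolate 5, whose oxygen then opens the lithium-activated epoxide at the adjacent secondary carbon by 5-exo-tet attack with inversion (carbon attack would be a disfavoured 5-(enolendo)-exo-tet closure), which sets the (5S) ring carbon and releases the (R)-tertiary alcohol without touching its C–O bond.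

Step 4
Reactants: 6 (1E)-1-[(5S)-5-[(2R)-2-hydroxy-6-methylhept-5-en-2-yl]oxolan-2-ylidene]-3-methylbutan-2-one; 7 2,2-dimethylpropanedioyl dichloride (dimethylmalonyl dichloride)
Product: 11 (2S)-2-[(2R)-2-hydroxy-6-methylhept-5-en-2-yl]-7-(1-hydroxy-2-methylpropylidene)-5,5-dimethyl-2,3-dihydro-1-benzofuran-4,6(5H,7H)-dione (target), via bis-silyl dienol ether 8 (not isolated), via monoacylated acid chloride 9 (not isolated), via O-silylated triketone 10 (not isolated)
Conditions: Me3SiOTf (2.4 equiv), Et3N (5 equiv), CH2Cl2, 0 °C; then 7 (1.1 equiv), −78 → 20 °C; then 1 M HCl, THF, 0 °C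
Reagents that add atoms: none
Why: Me3SiOTf/Et3N silylates the tertiary alcohol and converts the vinylogous ester into the 1-alkoxy-3-silyloxy-1,3-diene 8 by loss of a ring-methylene proton; the terminal dihydrofuran carbon of 8 (the future C3a), the most nucleophilic site as in a Chan-type diene, is C-acylated by one COCl of 7 to give 9, whose remaining silyl enol ether carbon (the future C7) then attacks the second COCl. The closest known reaction types are the Effenberger cyclization of enol ethers with malonyl dichlorides and the [3+3] cyclization of 1,3-bis(silyl enol ethers) with 1,3-dielectrophiles, both vinylogous Mukaiyama-type acylations. Ring B closes by a 6-(enolexo)-exo-trig acylation that is helped by the gem-dimethyl (Thorpe–Ingold) effect. No stereocentre is formed, and the two existing ones are remote from every acidic position and stay untouched. The step needs enolisation toward the ring methylene, which the hindered isopropyl methine (it would give a tetrasubstituted cross-conjugated enol ether) should secure, and C- instead of O-cyclisation, which is secured because the oxygen on the central carbon is the ring A ether oxygen and cannot be acylated, while 7 has no α-hydrogen (no ketene with Et3N), the tertiary hydroxyl is masked in situ, and the product is a strongly acidic β-triketone whose enolate is a thermodynamic sink. The acidic work-up cleaves the tertiary Me3Si ether of 10 and gives 11.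

Compound list
1 | geraniol, (2E)-3,7-dimethylocta-2,6-dien-1-ol | CC(C)=CCC/C(C)=C/CO | starting material
2 | [(2R,3R)-3-methyl-3-(4-methylpent-3-en-1-yl)oxiran-2-yl]methanol, (2R,3R)-2,3-epoxygeraniol | OC[C@H]1O[C@]1(C)CCC=C(C)C | intermediate
3 | (2R,3S)-3-(bromomethyl)-2-methyl-2-(4-methylpent-3-en-1-yl)oxirane | BrC[C@H]1O[C@]1(C)CCC=C(C)C | intermediate
4 | 5-methylhexane-2,4-dione | CC(=O)CC(=O)C(C)C | starting material
5 | 2-methyl-7-[(2R,3R)-3-methyl-3-(4-methylpent-3-en-1-yl)oxiran-2-yl]heptane-3,5-dione (present as its lithium enolate, not isolated) | CC(C)C(=O)CC(=O)CC[C@H]1O[C@]1(C)CCC=C(C)C | intermediate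
6 | (1E)-1-[(5S)-5-[(2R)-2-hydroxy-6-methylhept-5-en-2-yl]oxolan-2-ylidene]-3-methylbutan-2-one | CC(C)C(=O)/C=C1\CC[C@H](O1)[C@](C)(O)CCC=C(C)C | intermediate
7 | 2,2-dimethylpropanedioyl dichloride (dimethylmalonyl dichloride) | CC(C)(C(=O)Cl)C(=O)Cl | starting material
8 | (2S)-5-[(1Z)-3-methyl-2-(trimethylsilyloxy)but-1-en-1-yl]-2-[(2R)-6-methyl-2-(trimethylsilyloxy)hept-5-en-2-yl]-2,3-dihydrofuran (not isolated) | CC(C)/C(O[Si](C)(C)C)=C/C1=CC[C@H](O1)[C@](C)(O[Si](C)(C)C)CCC=C(C)C | intermediate
9 | 3-[(5S)-2-[(1Z)-3-methyl-2-(trimethylsilyloxy)but-1-en-1-yl]-5-[(2R)-6-methyl-2-(trimethylsilyloxy)hept-5-en-2-yl]-4,5-dihydrofuran-3-yl]-2,2-dimethyl-3-oxopropanoyl chloride (not isolated) | CC(C)/C(O[Si](C)(C)C)=C/C1=C(C(=O)C(C)(C)C(Cl)=O)C[C@H](O1)[C@](C)(O[Si](C)(C)C)CCC=C(C)C | intermediate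
10 | (2S)-7-(1-hydroxy-2-methylpropylidene)-5,5-dimethyl-2-[(2R)-6-methyl-2-(trimethylsilyloxy)hept-5-en-2-yl]-2,3-dihydro-1-benzofuran-4,6(5H,7H)-dione (not isolated) | CC(C)=CCC[C@@](C)(O[Si](C)(C)C)[C@@H]1CC2=C(O1)/C(=C(/O)C(C)C)C(=O)C(C)(C)C2=O | intermediate
11 | (2S)-2-[(2R)-2-hydroxy-6-methylhept-5-en-2-yl]-7-(1-hydroxy-2-methylpropylidene)-5,5-dimethyl-2,3-dihydro-1-benzofuran-4,6(5H,7H)-dione, CNP0317212.1 | CC(C)=CCC[C@@](C)(O)[C@@H]1CC2=C(O1)/C(=C(/O)C(C)C)C(=O)C(C)(C)C2=O | target

Total step count: 4
Longest linear sequence: 4 steps (1 → 2 → 3 → 6 → 11)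

Steps most likely to fail

Step 4. The enol silylation may remove the isopropyl methine proton instead of a ring-methylene proton. The first acylation may take place at the inner carbon and be followed by closure through the enol oxygen, which gives a lactone instead of the carbocycle. The hindered acid chloride may also react so slowly that the mono-acyl stage is hydrolysed on work-up. The fallback builds ring B first from an arene and closes ring A last; it sets out from bromide 3 and returns at 11. Phloroglucinol is C-acylated with isobutyryl chloride (AlCl3, PhNO2/CH2Cl2) to 2-methyl-1-(2,4,6-trihydroxyphenyl)propan-1-one F1. Dearomatising double C-methylation (NaOMe, MeI, MeOH) gives 3,5-dihydroxy-6,6-dimethyl-2-(2-methylpropanoyl)cyclohexa-2,4-dien-1-one F2. Its sodium enolate is C-alkylated at the remaining ring CH by 3 (NaOMe, MeOH) to 3,5-dihydroxy-6,6-dimethyl-4-{[(2R,3R)-3-methyl-3-(4-methylpent-3-en-1-yl)oxiran-2-yl]methyl}-2-(2-methylpropanoyl)cyclohexa-2,4-dien-1-one F3. On warming with base, F3 closes ring A by 5-exo epoxide opening through the enol oxygen next to the acyl-bearing carbon, with the same inversion as in step 3, to give 11. The isomer closed through the other enol oxygen would have to be separated.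

Step 3. The strongly basic dianion may fragment or eliminate the α-bromo epoxide instead of alkylating it, and over-deprotonation of the alkylated enolate may lead to cyclopropane formation. The epoxide opening may also stall, because the secondary oxirane carbon sits next to a quaternary centre, or it may be diverted to 6-endo attack under lithium assistance. The fallback lets the carbon nucleophile open an unhindered terminal epoxide and forms the ring C–O bond by cyclodehydration; it sets out from 2 and returns at 6. Payne rearrangement of 2 with in situ hydroxide opening (0.5 M NaOH, t-BuOH/H2O, 70 °C) inverts the oxirane CH once and gives (2S,3R)-3,7-dimethyloct-6-ene-1,2,3-triol F4. Selective sulfonylation of the primary hydroxyl (TsCl, Et3N, Bu2SnO cat., CH2Cl2) gives (2S,3R)-2,3-dihydroxy-3,7-dimethyloct-6-en-1-yl 4-methylbenzenesulfonate F5, and K2CO3 in MeOH closes it to (2R)-6-methyl-2-[(2S)-oxiran-2-yl]hept-5-en-2-ol F6. The dianion of 4 (LiN(iPr)2, THF) opens F6 at the terminal CH2 to (8S,9R)-8,9-dihydroxy-2,9,13-trimethyltetradec-12-ene-3,5-dione F7. Mild acid (pyridinium p-toluenesulfonate, 4 Å MS, CH2Cl2) cyclises and dehydrates F7 to 6.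

Step 2. Bromide ion or adventitious HBr may open the acid-labile trisubstituted epoxide during alkoxyphosphonium formation, and the epoxy bromide may decompose on purification. The fallback activates the hydroxyl under basic conditions as an arenesulfonate, with no bromide ion and no phosphonium intermediate; it sets out from 2 and returns at 6. TsCl, Et3N and DMAP (cat.) in CH2Cl2 at 0 °C give [(2R,3R)-3-methyl-3-(4-methylpent-3-en-1-yl)oxiran-2-yl]methyl 4-methylbenzenesulfonate F8, which is used in place of 3 in the dianion domino of step 3 (direct displacement of the sulfonate by the dianion carbon, then the same 5-exo epoxide opening) to give 6.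

Further compounds
F1 | step 4 | 2-methyl-1-(2,4,6-trihydroxyphenyl)propan-1-one | CC(C)C(=O)c1c(O)cc(O)cc1O
F2 | step 4 | 3,5-dihydroxy-6,6-dimethyl-2-(2-methylpropanoyl)cyclohexa-2,4-dien-1-one | CC(C)C(=O)C1=C(O)C=C(O)C(C)(C)C1=O
F3 | step 4 | 3,5-dihydroxy-6,6-dimethyl-4-{[(2R,3R)-3-methyl-3-(4-methylpent-3-en-1-yl)oxiran-2-yl]methyl}-2-(2-methylpropanoyl)cyclohexa-2,4-dien-1-one | CC(C)C(=O)C1=C(O)C(C[C@H]2O[C@]2(C)CCC=C(C)C)=C(O)C(C)(C)C1=O
F4 | step 3 | (2S,3R)-3,7-dimethyloct-6-ene-1,2,3-triol | OC[C@H](O)[C@](C)(O)CCC=C(C)C
F5 | step 3 | (2S,3R)-2,3-dihydroxy-3,7-dimethyloct-6-en-1-yl 4-methylbenzenesulfonate | Cc1ccc(cc1)S(=O)(=O)OC[C@H](O)[C@](C)(O)CCC=C(C)C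
F6 | step 3 | (2R)-6-methyl-2-[(2S)-oxiran-2-yl]hept-5-en-2-ol | C1O[C@@H]1[C@](C)(O)CCC=C(C)C
F7 | step 3 | (8S,9R)-8,9-dihydroxy-2,9,13-trimethyltetradec-12-ene-3,5-dione | CC(C)C(=O)CC(=O)CC[C@H](O)[C@](C)(O)CCC=C(C)C
F8 | step 2 | [(2R,3R)-3-methyl-3-(4-methylpent-3-en-1-yl)oxiran-2-yl]methyl 4-methylbenzenesulfonate | Cc1ccc(cc1)S(=O)(=O)OC[C@H]1O[C@]1(C)CCC=C(C)C
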